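**Retrosynthetic overview**
1. The C8 carbinol comes from methyl addition to a C8 ketone. The butanolide comes from a desymmetrizing Baeyer–Villiger ring expansion of a prochiral spiro-cyclobutanone, which sets C13 (key step).
2. The spiro-tetrahydrofuran comes from 5-exo oxa-Michael addition of a 9α-hydroxyl to a 3-alkylcyclobutenone. The 9α-OH/8-ketone pair comes from α-face dihydroxylation and oxidation of a C8=C9 alkene.
3. The C9–C11 bond comes from a B-alkyl Suzuki coupling of a C9 enol triflate with a vinyl cyclobutenyl fragment made from 3-ethoxycyclobutenone.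
4. The 19,6-lactone and C5–H come from a photoredox hydrolactonization of a 5(6)-ene methyl ester. Ring A comes from a CuH-catalysed desymmetrizing reductive aldol on 2-methylcyclohexane-1,3-dione.
5. Ring order: ring B (from the dione), ring A, γ-lactone, cyclobutenone (brought in), tetrahydrofuran, butanolide (by ring expansion).

Convention: labdane locants are used (decalin C1–C10, side chain C11–C16, C17 = methyl on C8, C18 = α-methyl on C4, C19 = β-carbonyl carbon on C4, C20 = β-methyl on C10; α is the face opposite C20). The target SMILES is read as (4S,5R,6R,8S,9S,10S,13S).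

**Route**

Step 1
Reactants: 1 cyclohexane-1,3-dione
Product: 2 2-methylcyclohexane-1,3-dione
Conditions: MeI, KOH, H2O/MeOH, 65 °C
Reagents that add atoms: iodomethane (CI)
Why: C-alkylation of the doubly stabilized 1,3-dione enolate with iodomethane in aqueous base (classical dione C-methylation); no stereocenter is formed.

Step 2
Reactants: 2 2-methylcyclohexane-1,3-dione; 3 acrolein; 4 methyl 2-bromopropanoate
Product: 8 methyl (E)-2-methyl-5-(1-methyl-2,6-dioxocyclohexyl)pent-2-enoate, via dione aldehyde 5 (not isolated), via phosphonium bromide 6 (not isolated), via phosphorus ylide 7 (not isolated)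
Conditions: acrolein (1.05 equiv), H2O, 25 °C; then methyl 2-bromopropanoate, PPh3, sat. aq. NaHCO3, 25 °C
Reagents that add atoms: none
Why: Uncatalysed Michael addition of the acidic dione to acrolein in water is followed in the same flask by an aqueous one-pot Wittig olefination (salt and stabilized ylide formed in situ), the α-methyl stabilized ylide giving the (E)-enoate while the aldol-prone aldehyde is never isolated; the quaternary carbon (future C10) is still prochiral.

Step 3
Reactants: 8 methyl (E)-2-methyl-5-(1-methyl-2,6-dioxocyclohexyl)pent-2-enoate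
Product: 9 methyl (1S,4aS,8aR)-8a-hydroxy-1,4a-dimethyl-5-oxodecahydronaphthalene-1-carboxylate
Conditions: Cu(OAc)2·H2O (5 mol%), (R)-DTBM-SEGPHOS (5.5 mol%), (EtO)2MeSiH (1.5 equiv), t-BuOH (1.2 equiv), toluene, 0 °C
Reagents that add atoms: none
Why: CuH-catalysed enantioselective reductive aldol cyclization (conjugate reduction, then intramolecular aldol) desymmetrizes the dione: the bisphosphine-bound copper enolate picks one of the two enantiotopic ketones (sets C10) through a closed six-membered copper aldolate transition state that puts ester and new hydroxyl cis and gives the cis-fused ketol, so the ester ends up cis to the angular methyl (sets C4; the C5 carbinol centre is erased in step 4), and the ligand antipode that gives this series is fixed in a pilot run.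

Step 4
Reactants: 9 methyl (1S,4aS,8aR)-8a-hydroxy-1,4a-dimethyl-5-oxodecahydronaphthalene-1-carboxylate
Product: 10 methyl (1S,4aS)-1,4a-dimethyl-5-oxo-1,2,3,4,4a,5,6,7-octahydronaphthalene-1-carboxylate
Conditions: SOCl2, pyridine, CH2Cl2, −20 → 0 °C
Reagents that add atoms: none
Why: Dehydration of the tertiary β-hydroxy ester through its chlorosulfite (E2-type elimination) can only give the 5(6)-alkene because C4 and C10 are quaternary and only C6 carries β-hydrogens, and the basic medium avoids cation-driven fragmentation.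

Step 5
Reactants: 10 methyl (1S,4aS)-1,4a-dimethyl-5-oxo-1,2,3,4,4a,5,6,7-octahydronaphthalene-1-carboxylate
Product: 11 keto lactone (4S,5R,6R,10S)-9-oxo-11,12,13,14,15,16,17-heptanorlabdan-19,6-olide
Conditions: 9-mesityl-3,6-di-tert-butyl-10-phenylacridinium tetrafluoroborate (5 mol%), PhSH (1.2 equiv), 1,2-dichloroethane, 450 nm LEDs, 25 °C
Reagents that add atoms: none
Why: Proposed new method: dealkylative anti-Markovnikov hydrolactonization of a methyl ester under acridinium photoredox catalysis — the excited acridinium oxidizes the C5=C6 alkene to its radical cation, the axial C19 ester carbonyl oxygen held over C6 on the β-face attacks the less substituted C6 in a 5-endo closure that leaves the tertiary C5 radical, thiophenol delivers hydrogen to C5 from the open α-face (trans ring fusion; sets C5 and C6), and the thiolate formed on catalyst turnover removes the methyl group from the O-methyl lactonium ion as thioanisole; the closest known reactions are the acridinium/thiol-catalysed anti-Markovnikov addition of carboxylic acids to alkenes and the halolactonization of alkyl esters with loss of the alkyl group.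

Step 6
Reactants: 11 keto lactone (4S,5R,6R,10S)-9-oxo-11,12,13,14,15,16,17-heptanorlabdan-19,6-olide
Product: 12 enol triflate (4S,5R,6R,10S)-9-(trifluoromethanesulfonyloxy)-11,12,13,14,15,16,17-heptanorlabd-8-en-19,6-olide
Conditions: KN(SiMe3)2, THF, −78 °C; PhNTf2, −78 → 0 °C
Reagents that add atoms: N-phenyl-bis(trifluoromethanesulfonimide) (O=S(=O)(N(c1ccccc1)S(=O)(=O)C(F)(F)F)C(F)(F)F)
Why: Kinetic deprotonation at C8 (the only enolizable position, C10 and C4 being quaternary) and O-sulfonylation give the enol triflate; no stereocenter is touched.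

Step 7
Reactants: 13 3-ethoxycyclobut-2-en-1-one
Product: 14 (1-ethenyl-3-ethoxycyclobut-2-en-1-yl)oxy(trimethyl)silane
Conditions: CH2=CHMgBr, THF, −78 °C; then Me3SiCl, −78 → 0 °C
Reagents that add atoms: vinylmagnesium bromide (C=C[Mg]Br); chlorotrimethylsilane (C[Si](C)(C)Cl)
Why: 1,2-Addition of the vinyl Grignard reagent to the carbonyl of the vinylogous ester (first half of a Stork–Danheiser transposition) with in situ silylation of the tertiary alkoxide; the carbinol centre is racemic and is destroyed in step 8.

Step 8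
Reactants: 12 enol triflate (4S,5R,6R,10S)-9-(trifluoromethanesulfonyloxy)-11,12,13,14,15,16,17-heptanorlabd-8-en-19,6-olide; 14 (1-ethenyl-3-ethoxycyclobut-2-en-1-yl)oxy(trimethyl)silane
Product: 17 cyclobutenone (4S,5R,6R,10S)-15-oxo-17-nor-15,16-cyclolabda-8,13-dien-19,6-olide, via alkylborane 15 (not isolated), via coupled silyl ether 16 (not isolated)
Conditions: 14, 9-BBN, THF, 0 → 25 °C; then 12, Pd(dppf)Cl2 (5 mol%), AsPh3, Cs2CO3, DMF/H2O, 50 °C; then 1 M HCl, THF, 0 °C
Reagents that add atoms: water (O)
Why: Anti-Markovnikov hydroboration of the terminal vinyl group and B-alkyl Suzuki–Miyaura coupling with the enol triflate form C9–C11, after which dilute acid ionizes the allylic silyloxy group and hydrolyses the enol ether to the transposed 3-alkylcyclobutenone; the C8=C9 position is fixed by the triflate.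

Step 9
Reactants: 17 cyclobutenone (4S,5R,6R,10S)-15-oxo-17-nor-15,16-cyclolabda-8,13-dien-19,6-olide
Product: 18 diol 8α,9α-dihydroxy-15-oxo-17-nor-15,16-cyclolabd-13-en-19,6β-olide
Conditions: OsO4 (2 mol%), NMO (1.2 equiv), citric acid, acetone/H2O, 0 → 25 °C
Reagents that add atoms: N-methylmorpholine N-oxide (C[N+]1([O-])CCOCC1); water (O)
Why: Upjohn syn-dihydroxylation, in which OsO4 attacks the electron-rich trisubstituted C8=C9 alkene faster than the electron-poor cyclobutenone and only from the α-face, opposite the axial C10 methyl and the β-lactone bridge, which sets the 9α-oxygen (C9) and a transient 8α-hydroxyl.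

Step 10
Reactants: 18 diol 8α,9α-dihydroxy-15-oxo-17-nor-15,16-cyclolabd-13-en-19,6β-olide
Product: 20 spiro-cyclobutanone 9α,13-epoxy-8,15-dioxo-17-nor-15,16-cyclolabdan-19,6β-olide, via hydroxy ketone 19 (not isolated)
Conditions: Dess–Martin periodinane, CH2Cl2, 0 °C; then DBU (3 equiv), 25 °C
Reagents that add atoms: none
Why: Dess–Martin oxidation of the secondary C8 alcohol (the tertiary C9–OH cannot be oxidized) is followed by base-mediated 5-exo oxa-Michael addition of the 9α-hydroxyl to the strained cyclobutenone, which closes the spiro-tetrahydrofuran with C9 unchanged and leaves C13 prochiral because its two CH2C(=O) arms are identical.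

Step 11
Reactants: 20 spiro-cyclobutanone 9α,13-epoxy-8,15-dioxo-17-nor-15,16-cyclolabdan-19,6β-olide
Product: 21 keto dilactone (13S)-9α,13-epoxy-8-oxo-17-norlabdane-19,6β:16,15-diolide
Conditions: (R)-3,3'-bis(2,4,6-triisopropylphenyl)-H8-BINOL hydrogen phosphate (10 mol%), 30% aq. H2O2 (1.5 equiv), CHCl3, −40 °C
Reagents that add atoms: hydrogen peroxide (OO)
Why: Chiral Brønsted acid-catalysed asymmetric Baeyer–Villiger ring expansion, in which only the strained cyclobutanone forms the Criegee adduct (the hindered C8 cyclohexanone does not) and the phosphate-bound adduct lets one of the two diastereotopic CH2 groups migrate to oxygen (1,2-shift), which sets C13 as S; the catalyst antipode matched to the substrate is fixed in a pilot run.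

Step 12
Reactants: 21 keto dilactone (13S)-9α,13-epoxy-8-oxo-17-norlabdane-19,6β:16,15-diolide
Product: 22 (13S)-8β-hydroxy-9α,13-epoxylabdane-19,6β:16,15-diolide
Conditions: MeMgBr, CeCl3, THF, −78 °C; then aq. NH4Cl
Reagents that add atoms: methylmagnesium bromide (C[Mg]Br)
Why: MeMgBr/CeCl3 addition to the α-alkoxy ketone is much faster than attack on either lactone at −78 °C, and the methyl group enters equatorially from the α-face because the axial C10 methyl and C6 oxygen block the β-face, giving the 8β-hydroxy-8α-methyl centre (sets C8).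

**Compound list**
1 | cyclohexane-1,3-dione | O=C1CCCC(=O)C1 | starting material
2 | 2-methylcyclohexane-1,3-dione | CC1C(=O)CCCC1=O | intermediate
3 | acrolein (prop-2-enal) | C=CC=O | starting material
4 | methyl 2-bromopropanoate (racemic) | CC(Br)C(=O)OC | starting material
5 | 3-(1-methyl-2,6-dioxocyclohexyl)propanal | O=CCCC1(C)C(=O)CCCC1=O | intermediate
6 | (1-methoxy-1-oxopropan-2-yl)triphenylphosphonium bromide | CC(C(=O)OC)[P+](c1ccccc1)(c1ccccc1)c1ccccc1.[Br-] | intermediate
7 | methyl 2-(triphenyl-λ5-phosphanylidene)propanoate | CC(C(=O)OC)=P(c1ccccc1)(c1ccccc1)c1ccccc1 | intermediate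
8 | methyl (E)-2-methyl-5-(1-methyl-2,6-dioxocyclohexyl)pent-2-enoate | C/C(=C\CCC1(C)C(=O)CCCC1=O)C(=O)OC | intermediate
9 | methyl (1S,4aS,8aR)-8a-hydroxy-1,4a-dimethyl-5-oxodecahydronaphthalene-1-carboxylate (cis-fused; OH, angular methyl and ester all cis) | C1CC[C@]2(O)[C@@](C)(C(=O)OC)CCC[C@]2(C)C1=O | intermediate
10 | methyl (1S,4aS)-1,4a-dimethyl-5-oxo-1,2,3,4,4a,5,6,7-octahydronaphthalene-1-carboxylate | C1CC=C2[C@@](C)(C(=O)OC)CCC[C@]2(C)C1=O | intermediate
11 | keto lactone (4S,5R,6R,10S)-9-oxo-11,12,13,14,15,16,17-heptanorlabdan-19,6-olide (5α-H, 6β-O) | C1C[C@H]2OC(=O)[C@@]3(C)CCC[C@@](C)([C@@H]23)C1=O | intermediate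
12 | enol triflate (4S,5R,6R,10S)-9-(trifluoromethanesulfonyloxy)-11,12,13,14,15,16,17-heptanorlabd-8-en-19,6-olide | C=1C[C@H]2OC(=O)[C@@]3(C)CCC[C@@](C)([C@@H]23)C=1OS(=O)(=O)C(F)(F)F | intermediate
13 | 3-ethoxycyclobut-2-en-1-one | CCOC1=CC(=O)C1 | starting material
14 | (1-ethenyl-3-ethoxycyclobut-2-en-1-yl)oxy(trimethyl)silane (racemic) | CCOC1=CC(C=C)(O[Si](C)(C)C)C1 | intermediate
15 | 9-[2-(3-ethoxy-1-trimethylsilyloxycyclobut-2-en-1-yl)ethyl]-9-borabicyclo[3.3.1]nonane | CCOC1=CC(CCB2C3CCCC2CCC3)(O[Si](C)(C)C)C1 | intermediate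
16 | coupled silyl ether: 12 with OTf replaced by 2-(3-ethoxy-1-trimethylsilyloxycyclobut-2-en-1-yl)ethyl (both epimers at the silyloxy carbon) | C=1C[C@H]2OC(=O)[C@@]3(C)CCC[C@@](C)([C@@H]23)C=1CCC4(O[Si](C)(C)C)C=C(OCC)C4 | intermediate
17 | cyclobutenone (4S,5R,6R,10S)-15-oxo-17-nor-15,16-cyclolabda-8,13-dien-19,6-olide (C9 carries 2-(3-oxocyclobut-1-en-1-yl)ethyl) | C=1C[C@H]2OC(=O)[C@@]3(C)CCC[C@@](C)([C@@H]23)C=1CCC4=CC(=O)C4 | intermediate
18 | diol 8α,9α-dihydroxy-15-oxo-17-nor-15,16-cyclolabd-13-en-19,6β-olide | O[C@@H]1C[C@H]2OC(=O)[C@@]3(C)CCC[C@@](C)([C@@H]23)[C@@]1(O)CCC1=CC(=O)C1 | intermediate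
19 | hydroxy ketone 9α-hydroxy-8,15-dioxo-17-nor-15,16-cyclolabd-13-en-19,6β-olide | O=C1C[C@H]2OC(=O)[C@@]3(C)CCC[C@@](C)([C@@H]23)[C@@]1(O)CCC1=CC(=O)C1 | intermediate
20 | spiro-cyclobutanone 9α,13-epoxy-8,15-dioxo-17-nor-15,16-cyclolabdan-19,6β-olide | O=C1C[C@H]2OC(=O)[C@@]3(C)CCC[C@@](C)([C@@H]23)[C@@]12CCC1(CC(=O)C1)O2 | intermediate
21 | keto dilactone (13S)-9α,13-epoxy-8-oxo-17-norlabdane-19,6β:16,15-diolide | O=C1C[C@H]2OC(=O)[C@@]3(C)CCC[C@@](C)([C@@H]23)[C@@]12CC[C@]1(COC(=O)C1)O2 | intermediate
22 | (13S)-8β-hydroxy-9α,13-epoxylabdane-19,6β:16,15-diolide, (4S,5R,6R,8S,9S,10S,13S) | C[C@]1(O)C[C@H]2OC(=O)[C@@]3(C)CCC[C@@](C)([C@@H]23)[C@@]12CC[C@]1(COC(=O)C1)O2 | target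

**Step count and risks**

Total step count: 12. Longest linear sequence: 11 steps (steps 1–6 and 8–12, from cyclohexane-1,3-dione); step 7 is a one-step side branch.

The three steps most likely to fail:

- **Step 5 (the proposed new step).** The alkene may be too electron-poor to oxidize, or the 5-endo closure by an ester oxygen may be too slow. The fallback uses known chemistry and sets out from 10. Iodine in acetonitrile at 50 °C closes the lactone by trans-diaxial iodolactonization, iodide removing the ester methyl, to give the 5α-iodo keto lactone F1. Bu3SnH with AIBN in toluene at 80 °C then replaces iodine by hydrogen from the α-face, and the route is rejoined at 11.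

- **Step 9.** OsO4 may also attack the cyclobutenone, or the diol may cyclize through the C8 hydroxyl before oxidation. The fallback sets out from 17 and masks the enone first. Methanol with catalytic NaOMe adds to the cyclobutenone to give the 3-methoxycyclobutanone alkene F2. OsO4/NMO then gives the methoxy diol F3, and Dess–Martin oxidation gives the methoxy hydroxy ketone F4. DBU expels methanol (E1cB) to regenerate the cyclobutenone as 19, which closes as in step 10, and the route is rejoined at 20.

- **Step 11.** The catalyst may give poor selection between the two CH2 groups on this 3,3-disubstituted cyclobutanone. The fallback sets out from 20 and gives up reagent control. Buffered mCPBA (NaHCO3, CH2Cl2) gives 21 together with the C13 epimer F5; the two are diastereomers and are separated by chromatography. F5 is recycled with DBU, which opens it by retro-oxa-Michael reaction to the hydroxy butenolide F6; this recloses to both epimers, and the route is rejoined at 21.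

**Further compounds**
F1 | step 5 | 5α-iodo keto lactone (5α-iodo-9-oxo-11,12,13,14,15,16,17-heptanorlabdan-19,6β-olide) | C1C[C@H]2OC(=O)[C@@]3(C)CCC[C@@](C)([C@@]23I)C1=O
F2 | step 9 | 3-methoxycyclobutanone alkene (17 with methanol added across the cyclobutenone) | C=1C[C@H]2OC(=O)[C@@]3(C)CCC[C@@](C)([C@@H]23)C=1CCC4(OC)CC(=O)C4
F3 | step 9 | methoxy diol (8α,9α-diol of F2) | O[C@@H]1C[C@H]2OC(=O)[C@@]3(C)CCC[C@@](C)([C@@H]23)[C@@]1(O)CCC1(OC)CC(=O)C1
F4 | step 9 | methoxy hydroxy ketone (9α-hydroxy-8-ketone of F3) | O=C1C[C@H]2OC(=O)[C@@]3(C)CCC[C@@](C)([C@@H]23)[C@@]1(O)CCC1(OC)CC(=O)C1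
F5 | step 11 | C13 epimer of 21, (13R)-9α,13-epoxy-8-oxo-17-norlabdane-19,6β:16,15-diolide | O=C1C[C@H]2OC(=O)[C@@]3(C)CCC[C@@](C)([C@@H]23)[C@@]12CC[C@@]1(COC(=O)C1)O2
F6 | step 11 | hydroxy butenolide 9α-hydroxy-8-oxo-17-norlabd-13-ene-19,6β:16,15-diolide | O=C1C[C@H]2OC(=O)[C@@]3(C)CCC[C@@](C)([C@@H]23)[C@@]1(O)CCC1=CC(=O)OC1
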